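**Numbering.** Compounds 1–27 are fixed by the steps below: 1 is (S)-citronellal, 11 the ring B phenol, 22 the precursor of the key step, 24 its product and 27 the target. Rings and atoms are labelled as follows: ring A is A1 C–OH, A2 side chain, A3 H, A4 biaryl carbon, A5 C–CH3, A6 H; ring B is B1 C–OH, B2 side chain, B3 and B4 H, B5 C–CH3, B6 biaryl carbon.

## Analysis of the target

The target 27 (C30H42O2) is an unsymmetrical biaryl of two 5-methyl-2-(6-methylhept-5-en-2-yl)phenol units. One unit is joined through the carbon para to its hydroxyl (ring A) and the other through the carbon ortho to its hydroxyl (ring B). It has two stereocentres, the benzylic carbons of the side chains on A2 and B2. Both are S, they are constitutionally alike, and they lie too far apart to influence each other, so each must be brought in or set independently. The sensitive groups are the two trisubstituted alkenes (acid, electrophiles, hydrogenation, hydride-abstracting oxidants), the two electron-rich phenols, and the tertiary benzylic C–H bonds, whose loss would erase the stereocentres. The A4–B6 axis carries three ortho substituents (A5 methyl, B1 oxygen, B5 methyl). A direct aryl–aryl coupling would therefore be slow, and an oxidative phenol coupling would not distinguish ortho from para positions. The difficulty is to build this hindered, unsymmetrically linked biaryl without touching the alkenes or the benzylic centres. The strategy rests on two features: the A5 methyl and the B1 oxygen face each other across the axis and can be read as the ends of a broken CH2–O bridge, and the A1 oxygen stands para to A4 just as a furan oxygen spans its two α carbons. Ring A can thus be grown on ring B from a furan and an alkyne held on the B1 oxygen.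

## Retrosynthetic reasoning

**27 ⇒ 24.** The A5 methyl and the B1 hydroxyl are joined into a benzylic CH2–O bond, which gives the 6H-benzo[c]chromenol 24. This bridge is the tether the ring-forming step needs. In the forward direction it must be cut by electron transfer, which selects the benzylic C–O bond and leaves isolated alkenes alone.

**24 ⇒ 22 (key disconnection).** Cutting A4–A5 and A1–A6 and returning the A1 oxygen to a furan removes both ring A and the pyran, leaving the aryl furan 22 with a propargyl group on the B1 oxygen. This is the place to cut because it replaces the hindered aryl–aryl coupling by an aryl–furan bond that is made as a ketone. The four-atom tether B6–B1–O–CH2 also fixes which alkyne carbon meets A4. The forward reaction is an intramolecular furan–alkyne cycloaddition followed by opening of the oxygen bridge towards A1.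

**22 ⇒ 20 + 21.** The O–CH2 bond is cut to the hindered phenol 20 and propargyl bromide 21. A simple O-alkylation makes it.

**20 ⇒ 18.** The furan C–O bond is opened to the γ-keto aldehyde 18, with the B1 oxygen still carrying its methoxymethyl group. One acid treatment should close the furan and free the phenol.

**18 ⇒ 15 + 1.** The bond between the ketone CH2 and the aldehyde α-carbon is cut. The aldehyde half is a second molecule of 1, which delivers the A2 stereocentre unchanged. Its α-carbon becomes furan C4 and later A2, so the configuration formed there does not matter. The other half is the aryl chloromethyl ketone 15.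

**15 ⇒ 12 + 13, and 12 ⇒ 11.** The B6–acyl bond is cut to the aryllithium derived from the methoxymethyl ether 12 and the chloroacetyl donor 13. B6 is the only free position ortho to the directing oxygen. 12 comes from the phenol 11.

**11 ⇒ 9 ⇒ 8 ⇒ 7 ⇒ 6 ⇒ 4.** The phenol 11 is taken back to a cyclohexenone at the same oxidation level, 9, which carries a sulfinyl leaving group on ring carbon C4. The only β-hydrogens of that carbon are ring hydrogens. The new double bond therefore cannot form towards the side chain, and aromatisation finishes through the ring C6–H. Placing the leaving group on the carbon that bears the side chain was avoided because elimination there could run into the side-chain methine and erase the B2 stereocentre. 9 arises by 1,3-oxidative transposition of the tertiary allylic alcohol 8, which moves the oxygen next to the side-chain carbon and leaves the methyl para to it. 8 comes from sulfide 7 by oxidation at sulfur. 7 comes from the α′-sulfanyl enone 6 and a methyl nucleophile. 6 comes from enone 4 by sulfenylation at its α′ CH2.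

**4 ⇒ 1 + 2.** The ring of 4 is cut by a Robinson disconnection into 1 and methyl vinyl ketone 2. The citronellal α-carbon becomes the ring carbon that bears the side chain, so the stereocentre of 1 is carried over untouched.

## Alternatives that were turned down

**Alternative 1:** In both side chains the bond between the benzylic carbon and the next chain carbon is cut. The forward key step is a twofold nickel-catalysed asymmetric hydrovinylation of the divinyl biaryl A2 with ethene A3 (cationic allylnickel catalyst with a chiral phosphoramidite), which gives the bis[(S)-but-3-en-2-yl] dimethoxy biaryl A1.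
- For it: both stereocentres are set in one catalytic step on an achiral precursor, either enantiomer is available by choice of ligand, and the two arms can be extended in parallel (hydroboration, then a B-alkyl cross-coupling with an isobutenyl halide). On step count and on freedom of configuration it is at least as strong as the chosen route.
- Against it: A2 is itself the tri-ortho-substituted biaryl and must first be made by a hindered cross-coupling. The two vinyl groups differ (one is flanked by a methoxy group), so one catalyst must give high selectivity in two unlike settings. Any shortfall shows up as a diastereomer of A1 that is hard to remove. Isomerisation of the 3-arylbutene units into conjugation would erase the centres. The route ends with cleavage of two aryl methyl ethers, one of them hindered, next to two acid-sensitive alkenes.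
- Comparison: the chosen route takes both centres ready-made from 1, never couples two arenes, and carries no O-methyl group to the end.

**Alternative 2:** Ring B is cut at B2–B3 and B1–B6. The forward key step is a cycloaddition of the siloxyalkyne A6 across C6 and C3 of the 3-aryl-4-methyl-2-pyrone A5, followed by decarboxylative loss of the lactone bridge. It gives the biaryl A4, in which A1 is a methyl ether and B1 a triisopropylsilyl ether.
- For it: the polarisation of the two partners fixes the regiochemistry, the gas loss makes the ring formation irreversible, and the two phenol oxygens emerge differentiated. On irreversibility and on differentiation it is stronger than the chosen key step.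
- Against it: A5 needs an aryl–pyrone bond at a carbon flanked by a methyl group and an ortho-substituted arene, which is again a hindered cross-coupling, and ring A must be made separately with its stereocentre. A6 is sensitive to moisture and heat and must form its bond at the congested C3 of the pyrone. A4 still needs a methyl ether cleavage in the presence of the alkenes.
- Comparison: the chosen route also makes one arene from a heterocycle, but the diene (the furan of 22) is assembled by condensation and not by coupling. Its dienophile is a plain propargyl ether, and its only late deprotection is the reductive opening of the tether itself.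

**Alternative 3:** The two aryl–benzylic bonds (A2 and B2 to their side chains) are cut. The forward key step is a twofold rhodium-catalysed asymmetric conjugate arylation of tert-butyl crotonate A9 by the biaryl bis(boronic acid) A8 (rhodium hydroxide complex with a chiral bisphosphine), which gives the bis[(S)-3-arylbutanoate] A7.
- For it: this reaction class is among the most dependable ways to set a benzylic methyl stereocentre, it is mild, and the ester groups allow flexible chain building. On the reliability of the individual stereo-determining event it is stronger than a chiral-pool route that depends on the optical purity of a purchased terpene.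
- Against it: A8 requires the hindered biaryl and a regioselective double borylation. The boronic acid next to the methoxy group is prone to protodeboronation under the aqueous basic conditions, and losses multiply over two arylations. Each arm of A7 then needs three further operations (reduction, activation, coupling with an isobutenyl organometallic) before two methyl ethers are cleaved.
- Comparison: the chosen route brings both side chains in complete, so no chain building follows the key step, and the only operation after ring formation is one reduction.

Key step: step 12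

Assumption: the A4–B6 axis (ortho groups CH3, CH3, OH, H) is treated as configurationally undefined, since the structure specifies no axial descriptor, and no axial control is attempted.
Assumption: (S)-citronellal of high optical purity is used for both halves; with two centres from the same source, the minor enantiomer ends up mostly in a diastereomer and not in the enantiomer of 27.

## Route

Step 1
Reactants: 1 (S)-citronellal; 2 methyl vinyl ketone
Product: 4 4-[(2S)-6-methylhept-5-en-2-yl]cyclohex-2-en-1-one (both C4 epimers), via keto aldehyde 3 (not isolated)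
Conditions: Et2NH (0.2 equiv), MeCN, 0 °C to rt; then aq. KOH, n-Bu4NOH (cat.), THF, 60 °C
Reagents that add atoms: none
Why: Robinson annulation: amine-catalysed (enamine) Michael addition of the aldehyde to the enone, then intramolecular aldol condensation. The ring carbon C4 forms as both epimers, which is harmless because it becomes aromatic; the side-chain stereocentre is β to the carbonyl and cannot enolise.

Step 2
Reactants: 4 4-[(2S)-6-methylhept-5-en-2-yl]cyclohex-2-en-1-one
Product: 6 4-[(2S)-6-methylhept-5-en-2-yl]-6-(phenylsulfanyl)cyclohex-2-en-1-one (diastereomer mixture), via lithium dienolate 5 (not isolated)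
Conditions: LiN(i-Pr)2, THF, −78 °C; then PhSO2SPh, −78 to −20 °C
Reagents that add atoms: S-phenyl benzenethiosulfonate, O=S(=O)(Sc1ccccc1)c1ccccc1
Why: Kinetic α′-deprotonation of the enone gives the cross-conjugated dienolate, which is sulfenylated at the ring CH2 (enolate sulfenylation). This puts the future leaving group on a carbon with no bond to the side chain.

Step 3
Reactants: 6 4-[(2S)-6-methylhept-5-en-2-yl]-6-(phenylsulfanyl)cyclohex-2-en-1-one
Product: 7 1-methyl-4-[(2S)-6-methylhept-5-en-2-yl]-6-(phenylsulfanyl)cyclohex-2-en-1-ol (diastereomer mixture)
Conditions: MeLi, CeCl3, THF, −78 °C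
Reagents that add atoms: methyllithium, [Li]C
Why: Organocerium 1,2-addition to the enone carbonyl. The weakly basic cerium reagent avoids enolisation of the acidic α-sulfanyl ketone and conjugate addition; the new carbinol configuration is irrelevant.

Step 4
Reactants: 7 1-methyl-4-[(2S)-6-methylhept-5-en-2-yl]-6-(phenylsulfanyl)cyclohex-2-en-1-ol
Product: 8 1-methyl-4-[(2S)-6-methylhept-5-en-2-yl]-6-(phenylsulfinyl)cyclohex-2-en-1-ol (diastereomer mixture)
Conditions: NaIO4, MeOH/H2O, 0 °C to rt
Reagents that add atoms: sodium periodate, [Na+].[O-]I(=O)(=O)=O
Why: Periodate oxidation of a sulfide stops at the sulfoxide and does not touch trisubstituted alkenes. Oxidising sulfur before the chromium step removes the sulfur lone pair that could otherwise take part in ionisation of the tertiary alcohol or be oxidised there.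

Step 5
Reactants: 8 1-methyl-4-[(2S)-6-methylhept-5-en-2-yl]-6-(phenylsulfinyl)cyclohex-2-en-1-ol
Product: 9 3-methyl-6-[(2S)-6-methylhept-5-en-2-yl]-4-(phenylsulfinyl)cyclohex-2-en-1-one (diastereomer mixture)
Conditions: pyridinium chlorochromate (C5H5NH[CrO3Cl]), NaOAc, 4 Å MS, CH2Cl2, rt
Reagents that add atoms: pyridinium chlorochromate, [O-][Cr](=O)(=O)Cl.c1cc[nH+]cc1 (supplies the carbonyl oxygen)
Why: Babler–Dauben oxidative transposition: the chromate ester of the tertiary allylic alcohol shifts by a [3,3] rearrangement and the secondary allylic chromate is oxidised to the enone. The carbonyl ends next to the carbon bearing the side chain and the methyl para to it; the sulfoxide is inert to hexavalent chromium and stable at room temperature.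

Step 6
Reactants: 9 3-methyl-6-[(2S)-6-methylhept-5-en-2-yl]-4-(phenylsulfinyl)cyclohex-2-en-1-one
Product: 11 5-methyl-2-[(2S)-6-methylhept-5-en-2-yl]phenol, via dienone 10 (not isolated)
Conditions: NaHCO3 (solid), toluene, 100 °C
Reagents that add atoms: none
Why: Thermal syn-elimination of the sulfoxide: the only β-hydrogens are on ring C5, so the C4=C5 bond forms and the 2,4-dienone enolises through ring C6–H to the phenol. The side-chain methine is never involved, so the S configuration is kept; the allylic sulfoxide–sulfenate equilibrium is unproductive without a thiophile.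

Step 7
Reactants: 11 5-methyl-2-[(2S)-6-methylhept-5-en-2-yl]phenol
Product: 12 2-(methoxymethoxy)-4-methyl-1-[(2S)-6-methylhept-5-en-2-yl]benzene
Conditions: MOMCl, i-Pr2NEt, CH2Cl2, 0 °C to rt
Reagents that add atoms: chloromethyl methyl ether, COCCl
Why: O-alkylation of the phenol (acetal protection). The methoxymethyl group directs the next metalation and leaves under the acid of the furan-forming step.

Step 8
Reactants: 12 2-(methoxymethoxy)-4-methyl-1-[(2S)-6-methylhept-5-en-2-yl]benzene; 13 2-chloro-N-methoxy-N-methylacetamide
Product: 15 2-chloro-1-{2-(methoxymethoxy)-6-methyl-3-[(2S)-6-methylhept-5-en-2-yl]phenyl}ethan-1-one, via aryllithium 14 (not isolated)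
Conditions: n-BuLi, TMEDA, Et2O, 0 °C to rt; then 13, THF, −78 to 0 °C; aq. NH4Cl
Reagents that add atoms: none
Why: Directed ortho-metalation: B6 is the only free position ortho to the acetal oxygen, since B2 carries the side chain. Acylation by the N-methoxy-N-methyl amide stops at the ketone through the chelated tetrahedral intermediate and keeps the chloride.

Step 9
Reactants: 1 (S)-citronellal; 15 2-chloro-1-{2-(methoxymethoxy)-6-methyl-3-[(2S)-6-methylhept-5-en-2-yl]phenyl}ethan-1-one
Product: 18 4-{2-(methoxymethoxy)-6-methyl-3-[(2S)-6-methylhept-5-en-2-yl]phenyl}-2-[(2S)-6-methylhept-5-en-2-yl]-4-oxobutanal (both C2 epimers), via enamine 16 (not isolated), via iminium chloride 17 (not isolated)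
Conditions: 1 (1.5 equiv), pyrrolidine, 4 Å MS, MeCN, rt; then 15, NaI (cat.), 70 °C; then AcOH, NaOAc, H2O, rt
Reagents that add atoms: water, O
Why: Stork enamine alkylation: the aldehyde enamine is C-alkylated by the α-halo ketone (iodide formed in situ) and the iminium salt is hydrolysed to the 1,4-keto aldehyde. The new α-centre forms as both epimers and becomes sp2 in the furan; the side-chain centre is β to the aldehyde and untouched, and the two ortho groups shield the ketone from attack.

Step 10
Reactants: 18 4-{2-(methoxymethoxy)-6-methyl-3-[(2S)-6-methylhept-5-en-2-yl]phenyl}-2-[(2S)-6-methylhept-5-en-2-yl]-4-oxobutanal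
Product: 20 3-methyl-6-[(2S)-6-methylhept-5-en-2-yl]-2-{4-[(2S)-6-methylhept-5-en-2-yl]furan-2-yl}phenol, via MOM-protected furan 19 (not isolated)
Conditions: p-TsOH·H2O (0.2 equiv), MeOH/THF, 50 °C
Reagents that add atoms: none
Why: Paal–Knorr cyclodehydration of the γ-keto aldehyde gives the 2-aryl-4-alkylfuran, and the same acid in methanol removes the acetal by exchange with the solvent. The remote trisubstituted alkenes should tolerate catalytic sulfonic acid at this temperature.

Step 11
Reactants: 20 3-methyl-6-[(2S)-6-methylhept-5-en-2-yl]-2-{4-[(2S)-6-methylhept-5-en-2-yl]furan-2-yl}phenol; 21 propargyl bromide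
Product: 22 2-{6-methyl-3-[(2S)-6-methylhept-5-en-2-yl]-2-(prop-2-yn-1-yloxy)phenyl}-4-[(2S)-6-methylhept-5-en-2-yl]furan
Conditions: Cs2CO3, DMF, rt
Reagents that add atoms: none
Why: Williamson ether synthesis: the hindered phenoxide is O-alkylated by an unhindered propargylic bromide.

Step 12
Reactants: 22 2-{6-methyl-3-[(2S)-6-methylhept-5-en-2-yl]-2-(prop-2-yn-1-yloxy)phenyl}-4-[(2S)-6-methylhept-5-en-2-yl]furan
Product: 24 1-methyl-4,9-bis[(2S)-6-methylhept-5-en-2-yl]-6H-benzo[c]chromen-8-ol, via oxa-bridged cycloadduct 23 (not isolated)
Conditions: 1,2-dichlorobenzene (0.02 M, degassed), 2,6-di-tert-butyl-4-methylphenol (0.1 equiv), sealed tube, 170 °C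
Reagents that add atoms: none
Why: The furan of 22 acts as the 4π component through A4–A3–A2–A1 and the terminal alkyne as the 2π component in a thermal suprafacial intramolecular [4+2] cycloaddition, giving the 7-oxanorbornadiene 23; this is the known reaction type of furans with tethered alkynes, 2-arylfurans with an aryl propargyl ether included. The pyran closes as the six-membered tether ring in an exo mode, because the B6–B1–O–CH2 chain can bring only the inner alkyne carbon A5 to A4, and the carbocycle of ring A closes in the same event as the six-membered cycloadduct ring through A4–A5 and A1–A6. The cycloaddition is reversible and is pulled forward by heterolysis of the A4–O bond, which leaves a cation that is tertiary, benzylic to ring B and doubly allylic; loss of the A1 hydrogen then gives the phenol, so the oxygen stays on A1. No stereocentre is created in 24: the two bridgehead centres of 23 vanish on aromatisation, so both furan faces converge, and the side-chain centres are not touched. The step needs regiocontrol, which the four-atom tether and the direction of bridge opening supply, and chemoselectivity over the two side-chain alkenes, which are unactivated and not held near the furan. The B5 methyl twists ring B out of the furan plane and so hangs the propargyl group over the furan face. Because B2 and B6 both carry carbon, the aromatic Claisen rearrangement cannot finish by enolisation, but the first [3,3] shift to an allenyl dienone remains possible and could leak to rearranged ketones at higher temperature, which is why the lowest temperature that turns 22 over and high dilution are chosen. The hindered phenol additive suppresses radical chemistry at the benzylic and allylic positions and acts as a mild proton shuttle for the bridge opening.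

Step 13
Reactants: 24 1-methyl-4,9-bis[(2S)-6-methylhept-5-en-2-yl]-6H-benzo[c]chromen-8-ol
Product: 27 2',6-dimethyl-3,5'-bis[(2S)-6-methylhept-5-en-2-yl]-[1,1'-biphenyl]-2,4'-diol, via lithium phenoxide 25 (not isolated), via benzylic organolithium 26 (not isolated)
Conditions: n-BuLi (1.05 equiv), THF, −78 °C; then lithium 4,4′-di-tert-butylbiphenylide (LiDBB, 3 equiv), −78 to −30 °C; then MeOH, aq. NH4Cl
Reagents that add atoms: none
Why: Reductive cleavage of a benzyl aryl ether by an arene radical anion: electron transfer into the biaryl breaks the benzylic C–O bond to a benzylic radical and the B1 phenoxide, a second electron gives the benzyllithium, and the quench turns it into the A5 methyl. Isolated alkenes are not reduced without a proton source, the A1 phenoxide protects ring A, and the tertiary benzylic C–H bonds are not acidic enough to be deprotonated at this temperature.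

## Compound list

1 | (3S)-3,7-dimethyloct-6-enal, (S)-citronellal | CC(C)=CCC[C@H](C)CC=O | starting material
2 | but-3-en-2-one, methyl vinyl ketone | C=CC(C)=O | starting material
3 | 2-[(2S)-6-methylhept-5-en-2-yl]-5-oxohexanal (both C2 epimers) | CC(C)=CCC[C@H](C)C(C=O)CCC(C)=O | intermediate (not isolated)
4 | 4-[(2S)-6-methylhept-5-en-2-yl]cyclohex-2-en-1-one (both C4 epimers) | CC(C)=CCC[C@H](C)C1CCC(=O)C=C1 | intermediate
5 | lithium 4-[(2S)-6-methylhept-5-en-2-yl]cyclohexa-1,5-dien-1-olate | CC(C)=CCC[C@H](C)C1CC=C(O[Li])C=C1 | intermediate (not isolated)
6 | 4-[(2S)-6-methylhept-5-en-2-yl]-6-(phenylsulfanyl)cyclohex-2-en-1-one | CC(C)=CCC[C@H](C)C1CC(Sc2ccccc2)C(=O)C=C1 | intermediate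
7 | 1-methyl-4-[(2S)-6-methylhept-5-en-2-yl]-6-(phenylsulfanyl)cyclohex-2-en-1-ol | CC(C)=CCC[C@H](C)C1CC(Sc2ccccc2)C(C)(O)C=C1 | intermediate
8 | 1-methyl-4-[(2S)-6-methylhept-5-en-2-yl]-6-(phenylsulfinyl)cyclohex-2-en-1-ol | CC(C)=CCC[C@H](C)C1CC(S(=O)c2ccccc2)C(C)(O)C=C1 | intermediate
9 | 3-methyl-6-[(2S)-6-methylhept-5-en-2-yl]-4-(phenylsulfinyl)cyclohex-2-en-1-one | CC(C)=CCC[C@H](C)C1CC(S(=O)c2ccccc2)C(C)=CC1=O | intermediate
10 | 3-methyl-6-[(2S)-6-methylhept-5-en-2-yl]cyclohexa-2,4-dien-1-one | CC(C)=CCC[C@H](C)C1C=CC(C)=CC1=O | intermediate (not isolated)
11 | 5-methyl-2-[(2S)-6-methylhept-5-en-2-yl]phenol (ring B phenol) | CC(C)=CCC[C@H](C)c1ccc(C)cc1O | intermediate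
12 | 2-(methoxymethoxy)-4-methyl-1-[(2S)-6-methylhept-5-en-2-yl]benzene | CC(C)=CCC[C@H](C)c1ccc(C)cc1OCOC | intermediate
13 | 2-chloro-N-methoxy-N-methylacetamide | CON(C)C(=O)CCl | starting material
14 | {2-(methoxymethoxy)-6-methyl-3-[(2S)-6-methylhept-5-en-2-yl]phenyl}lithium | CC(C)=CCC[C@H](C)c1ccc(C)c([Li])c1OCOC | intermediate (not isolated)
15 | 2-chloro-1-{2-(methoxymethoxy)-6-methyl-3-[(2S)-6-methylhept-5-en-2-yl]phenyl}ethan-1-one | CC(C)=CCC[C@H](C)c1ccc(C)c(C(=O)CCl)c1OCOC | intermediate
16 | 1-[(1E,3S)-3,7-dimethylocta-1,6-dien-1-yl]pyrrolidine | CC(C)=CCC[C@H](C)/C=C/N1CCCC1 | intermediate (not isolated)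
17 | 1-{(3S)-2-(2-{2-(methoxymethoxy)-6-methyl-3-[(2S)-6-methylhept-5-en-2-yl]phenyl}-2-oxoethyl)-3,7-dimethyloct-6-en-1-ylidene}pyrrolidin-1-ium chloride | CC(C)=CCC[C@H](C)C(C=[N+]1CCCC1)CC(=O)c1c(C)ccc([C@@H](C)CCC=C(C)C)c1OCOC.[Cl-] | intermediate (not isolated)
18 | 4-{2-(methoxymethoxy)-6-methyl-3-[(2S)-6-methylhept-5-en-2-yl]phenyl}-2-[(2S)-6-methylhept-5-en-2-yl]-4-oxobutanal (both C2 epimers) | CC(C)=CCC[C@H](C)C(C=O)CC(=O)c1c(C)ccc([C@@H](C)CCC=C(C)C)c1OCOC | intermediate
19 | 2-{2-(methoxymethoxy)-6-methyl-3-[(2S)-6-methylhept-5-en-2-yl]phenyl}-4-[(2S)-6-methylhept-5-en-2-yl]furan | CC(C)=CCC[C@H](C)c1coc(-c2c(C)ccc([C@@H](C)CCC=C(C)C)c2OCOC)c1 | intermediate (not isolated)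
20 | 3-methyl-6-[(2S)-6-methylhept-5-en-2-yl]-2-{4-[(2S)-6-methylhept-5-en-2-yl]furan-2-yl}phenol | CC(C)=CCC[C@H](C)c1coc(-c2c(C)ccc([C@@H](C)CCC=C(C)C)c2O)c1 | intermediate
21 | 3-bromoprop-1-yne, propargyl bromide | C#CCBr | starting material
22 | 2-{6-methyl-3-[(2S)-6-methylhept-5-en-2-yl]-2-(prop-2-yn-1-yloxy)phenyl}-4-[(2S)-6-methylhept-5-en-2-yl]furan | CC(C)=CCC[C@H](C)c1coc(-c2c(C)ccc([C@@H](C)CCC=C(C)C)c2OCC#C)c1 | intermediate (precursor of the key step)
23 | 1-methyl-4,9-bis[(2S)-6-methylhept-5-en-2-yl]-8,10a-epoxy-8,10a-dihydro-6H-benzo[c]chromene (both bridgehead diastereomers) | CC(C)=CCC[C@H](C)C1=CC23OC1C=C2COc1c3c(C)ccc1[C@@H](C)CCC=C(C)C | intermediate (not isolated)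
24 | 1-methyl-4,9-bis[(2S)-6-methylhept-5-en-2-yl]-6H-benzo[c]chromen-8-ol | CC(C)=CCC[C@H](C)c1cc2c(cc1O)COc1c-2c(C)ccc1[C@@H](C)CCC=C(C)C | intermediate (product of the key step)
25 | lithium 1-methyl-4,9-bis[(2S)-6-methylhept-5-en-2-yl]-6H-benzo[c]chromen-8-olate | CC(C)=CCC[C@H](C)c1cc2c(cc1O[Li])COc1c-2c(C)ccc1[C@@H](C)CCC=C(C)C | intermediate (not isolated)
26 | dilithium 2'-(lithiomethyl)-6-methyl-3,5'-bis[(2S)-6-methylhept-5-en-2-yl]-[1,1'-biphenyl]-2,4'-bis(olate) | CC(C)=CCC[C@H](C)c1cc(-c2c(C)ccc([C@@H](C)CCC=C(C)C)c2O[Li])c(C[Li])cc1O[Li] | intermediate (not isolated)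
27 | 2',6-dimethyl-3,5'-bis[(2S)-6-methylhept-5-en-2-yl]-[1,1'-biphenyl]-2,4'-diol | CC(C)=CCC[C@H](C)c1cc(-c2c(C)ccc([C@@H](C)CCC=C(C)C)c2O)c(C)cc1O | target

## Step count and risk

Total step count: 13. Longest linear sequence: 13 steps, from 1 to 27. The second molecule of 1 enters at step 9 without steps of its own.

Steps least certain to work:

**Step 12 (key step).**
- What may go wrong: the cycloaddition of the unactivated terminal alkyne may be too slow at a temperature the substrate survives. At higher temperature the reversible [3,3] shift of the aryl propargyl ether can drain material into rearranged ketones, and incomplete bridge opening lets the cycloadduct revert.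
- Fallback: it sets out from 22 and comes back at 24. Catalytic t-BuOK in THF at 0 °C isomerises the propargyl ether to the allenyl ether F1. Its terminal C=C bond is a more reactive 2π partner and cannot undergo a Claisen shift. After removal of the base, heating in toluene at 80–100 °C should give the oxa-bridged adduct with an exocyclic enol ether, F2. Catalytic pyridinium p-toluenesulfonate then opens the bridge at A4 (the cation is further stabilised by the enol ether) and moves a hydrogen from A6 to the bridging CH, which leads to 24. Base-induced propargyl-to-allenyl isomerisation and intramolecular furan cycloadditions of allenyl ethers are both known chemistry. The opening is done with acid, not base, to keep the oxygen on A1.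

**Step 9.**
- What may go wrong: N-alkylation of the aldehyde enamine and self-condensation of the aldehyde can outrun C-alkylation, leaving 15 unconverted.
- Fallback: it sets out from 1 and 12 and comes back at 18. 1 is condensed with 1,1-dimethylhydrazine to the hydrazone F3. F3 is deprotonated with LiN(i-Pr)2 and alkylated with 2-bromo-N-methoxy-N-methylacetamide to the hydrazone amide F4. The aryllithium 14, made from 12 as in step 8, adds to the amide of F4 to give the aryl ketone hydrazone F5. Cleavage of the hydrazone with aqueous CuCl2 in buffered THF gives 18. The hydrazine is removed before the acid step so that it cannot form an N-aminopyrrole. This route makes the same bonds in the reverse order and does not need 15.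

**Step 8.**
- What may go wrong: metalation at B6, which is flanked by the acetal oxygen and the B5 methyl, may be slow, so that deprotonation elsewhere (benzylic or allylic) competes. The aryllithium may also enolise 13 instead of adding to it.
- Fallback: it sets out from 11 and comes back at 15. Magnesium-mediated ortho-formylation (MgCl2, Et3N, paraformaldehyde, MeCN, reflux) can only attack B6 and gives the salicylaldehyde F6. Protection with MOMCl gives F7. Chloromethyllithium (from ICH2Cl and MeLi·LiBr at −78 °C) adds to give the chlorohydrin F8, and Dess–Martin oxidation gives 15.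

**Step 13.**
- What may go wrong: electron transfer into the phenoxide-bearing, twisted biaryl may be sluggish, so cleavage is incomplete, or excess reagent may begin to reduce the arenes.
- Fallback: it sets out from 24 and comes back at 27. Sodium benzenethiolate (PhSNa) in DMF at 110 °C opens the pyran by substitution at the benzylic carbon with the B1 phenoxide as leaving group, giving the benzylic sulfide F9. Bu3SnH with azobisisobutyronitrile in toluene at 100 °C then cleaves the benzylic C–S bond homolytically and leaves the A5 methyl.

**Step 5.**
- What may go wrong: in the acidic chromium medium the tertiary allylic alcohol may ionise and dehydrate before the chromate ester rearranges, and the bulky sulfinyl neighbour may slow the shift.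
- Fallback: a sulfur-free sequence that sets out from 4 and comes back at 11. MeLi adds to 4 to give the tertiary allylic alcohol F10. Pyridinium chlorochromate transposes it to the enone F11. LiN(i-Pr)2 and Me3SiCl give the cross-conjugated silyl dienol ether F12, and Pd(OAc)2 (divalent palladium) in MeCN dehydrogenates it to the dienone, which tautomerises to 11. This is shorter, but hydride elimination can also run towards the side-chain methine, so the optical purity of 11 would have to be checked before going on. That is why it is not the first choice.

## Further compounds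

F1 | step 12 | 2-{6-methyl-3-[(2S)-6-methylhept-5-en-2-yl]-2-(propa-1,2-dien-1-yloxy)phenyl}-4-[(2S)-6-methylhept-5-en-2-yl]furan | CC(C)=CCC[C@H](C)c1coc(-c2c(C)ccc([C@@H](C)CCC=C(C)C)c2OC=C=C)c1
F2 | step 12 | 1-methyl-4,9-bis[(2S)-6-methylhept-5-en-2-yl]-8,10a-epoxy-7,8-dihydro-10aH-benzo[c]chromene | CC(C)=CCC[C@H](C)C1=CC23OC1CC2=COc1c3c(C)ccc1[C@@H](C)CCC=C(C)C
F3 | step 9 | (E)-2-[(3S)-3,7-dimethyloct-6-en-1-ylidene]-1,1-dimethylhydrazine | CC(C)=CCC[C@H](C)C/C=N/N(C)C
F4 | step 9 | (4S)-3-[(E)-(2,2-dimethylhydrazinylidene)methyl]-N-methoxy-N,4,8-trimethylnon-7-enamide (both C3 epimers) | CC(C)=CCC[C@H](C)C(/C=N/N(C)C)CC(=O)N(C)OC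
F5 | step 9 | (4S)-3-[(E)-(2,2-dimethylhydrazinylidene)methyl]-1-{2-(methoxymethoxy)-6-methyl-3-[(2S)-6-methylhept-5-en-2-yl]phenyl}-4,8-dimethylnon-7-en-1-one (both C3 epimers) | CC(C)=CCC[C@H](C)C(/C=N/N(C)C)CC(=O)c1c(C)ccc([C@@H](C)CCC=C(C)C)c1OCOC
F6 | step 8 | 2-hydroxy-6-methyl-3-[(2S)-6-methylhept-5-en-2-yl]benzaldehyde | CC(C)=CCC[C@H](C)c1ccc(C)c(C=O)c1O
F7 | step 8 | 2-(methoxymethoxy)-6-methyl-3-[(2S)-6-methylhept-5-en-2-yl]benzaldehyde | CC(C)=CCC[C@H](C)c1ccc(C)c(C=O)c1OCOC
F8 | step 8 | 2-chloro-1-{2-(methoxymethoxy)-6-methyl-3-[(2S)-6-methylhept-5-en-2-yl]phenyl}ethan-1-ol | CC(C)=CCC[C@H](C)c1ccc(C)c(C(O)CCl)c1OCOC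
F9 | step 13 | 6-methyl-3,5'-bis[(2S)-6-methylhept-5-en-2-yl]-2'-[(phenylsulfanyl)methyl]-[1,1'-biphenyl]-2,4'-diol | CC(C)=CCC[C@H](C)c1cc(-c2c(C)ccc([C@@H](C)CCC=C(C)C)c2O)c(CSc2ccccc2)cc1O
F10 | step 5 | 1-methyl-4-[(2S)-6-methylhept-5-en-2-yl]cyclohex-2-en-1-ol | CC(C)=CCC[C@H](C)C1CCC(C)(O)C=C1
F11 | step 5 | 3-methyl-6-[(2S)-6-methylhept-5-en-2-yl]cyclohex-2-en-1-one | CC(C)=CCC[C@H](C)C1CCC(C)=CC1=O
F12 | step 5 | trimethyl({5-methyl-2-[(2S)-6-methylhept-5-en-2-yl]cyclohexa-1,5-dien-1-yl}oxy)silane | CC(C)=CCC[C@H](C)C1=C(O[Si](C)(C)C)C=C(C)CC1
A1 | alternative 1 | 3,5'-bis[(2S)-but-3-en-2-yl]-2,4'-dimethoxy-2',6-dimethyl-1,1'-biphenyl | C=C[C@H](C)c1cc(-c2c(C)ccc([C@@H](C)C=C)c2OC)c(C)cc1OC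
A2 | alternative 1 | 3,5'-diethenyl-2,4'-dimethoxy-2',6-dimethyl-1,1'-biphenyl | C=Cc1cc(-c2c(C)ccc(C=C)c2OC)c(C)cc1OC
A3 | alternative 1 | ethene | C=C
A4 | alternative 2 | {[4'-methoxy-2',6-dimethyl-3,5'-bis[(2S)-6-methylhept-5-en-2-yl]-[1,1'-biphenyl]-2-yl]oxy}tri(propan-2-yl)silane | CC(C)=CCC[C@H](C)c1cc(-c2c(C)ccc([C@@H](C)CCC=C(C)C)c2O[Si](C(C)C)(C(C)C)C(C)C)c(C)cc1OC
A5 | alternative 2 | 3-{4-methoxy-2-methyl-5-[(2S)-6-methylhept-5-en-2-yl]phenyl}-4-methyl-2H-pyran-2-one | Cc1ccoc(=O)c1-c1cc([C@@H](C)CCC=C(C)C)c(OC)cc1C
A6 | alternative 2 | {[(3S)-3,7-dimethyloct-6-en-1-yn-1-yl]oxy}tri(propan-2-yl)silane | CC(C)=CCC[C@H](C)C#CO[Si](C(C)C)(C(C)C)C(C)C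
A7 | alternative 3 | di-tert-butyl (3S,3'S)-3,3'-(2,4'-dimethoxy-2',6-dimethyl-[1,1'-biphenyl]-3,5'-diyl)dibutanoate | CC(C)(C)OC(=O)C[C@H](C)c1cc(-c2c(C)ccc([C@@H](C)CC(=O)OC(C)(C)C)c2OC)c(C)cc1OC
A8 | alternative 3 | (2,4'-dimethoxy-2',6-dimethyl-[1,1'-biphenyl]-3,5'-diyl)diboronic acid | OB(O)c1cc(-c2c(C)ccc(B(O)O)c2OC)c(C)cc1OC
A9 | alternative 3 | tert-butyl (E)-but-2-enoate | C/C=C/C(=O)OC(C)(C)C
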